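## Structural features

The target is a cyclohex-4-ene-1,3-diol. Its ring is numbered here C1 (secondary allylic carbinol), C2=C3, C4 (methylene), C5 (tertiary carbinol) and C6 (methylene). C5 also carries an unbranched sixteen-carbon chain (C1′ to C16′) with a (Z)-C12′=C13′ double bond and a phenyl ring on C16′. The two stereocentres, C1 (S) and C5 (S), are separated by C6 and are 1,3-cis, so both oxygens can sit diaxial on one face of the half-chair. C5 is a fully substituted carbinol whose two ring arms differ only two atoms out, so its absolute configuration is the real difficulty; C1 must then be set relative to it across the ring. The fragile parts are the allylic secondary alcohol, the acid-sensitive tertiary alcohol, the isolated (Z)-alkene (electrophiles, isomerisation, over-reduction), and any C1-carbonyl intermediate, which could lose water from C5 and aromatise. The distal phenyl ring forbids any dissolving-metal step once it is in place. The key step exploits the fact that C1 to C6 with the chain on C5 are a masked monoalkylbenzene. After dearomatisation and oxygenation of the ipso carbon C5, the C5 oxygen lies 1,3 to one carbon of the remaining C1=C2 alkene. A carbonate tether can relay it to C1 on its own face, and the iodine left on C2 then moves the double bond to C2=C3.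

## Logic of the disconnections

18 ⇒ 17. The (Z)-C12′=C13′ double bond is traced back to a C12′≡C13′ triple bond; no skeletal bond is cut. An alkyne tolerates electrophilic iodine far better than an alkene and returns the (Z) geometry by syn addition of hydrogen. The forward step must stop at the alkene and leave the ring alkene and the allylic C1–O bond alone.

17 ⇒ 16. The O–H bonds on C1 and C5 are joined through one carbonyl carbon into a bridged carbonate. The cis-1,3 relationship is then held in a ring and only has to be preserved. The forward step is an acyl transfer to solvent that breaks no C–O bond at a stereocentre.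

16 ⇒ 15. The C2=C3 double bond is replaced by C2–I and C3–H. This turns the allylic system into the direct adduct of an alkene, an oxygen nucleophile and an iodine electrophile. The forward elimination must go toward C3 only.

15 ⇒ 14. The C1–O and C2–I bonds are cut, which opens the carbonate ring and restores a C1=C2 alkene and an acyclic tert-butyl carbonate on C5. This is the largest simplification: one stereocentre and an isolated alkene replace three stereocentres and a bicycle. The forward step must deliver oxygen to C1 and not C2, on the face of the C5 oxygen, and must spare the triple bond.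

14 ⇒ 11 + 12. The O–C(=O) bond on the C5 oxygen is cut, leaving the tertiary alcohol; its alkoxide 13 is the species acylated. The demand is acylation of a hindered tertiary hydroxyl without elimination.

11 ⇒ 8 + 9. The C11′–C12′ bond is cut between a primary sp3 carbon and the alkyne terminus, by way of acetylide 10. This is the only entry point for the second phenyl ring, and it lies after the dissolving-metal step. The alkylation must tolerate the free tertiary hydroxyl, at the cost of one extra equivalent of 10.

8 ⇒ 7. C11′–I is traced to C11′–OH, the form that survives the earlier reduction and oxidation. The primary hydroxyl must be activated in the presence of the tertiary one.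

7 ⇒ 6. The C4–H bond is traced to an epoxide across C4–C5. The problem of a carbinol with two nearly identical ring arms becomes face selection on a trisubstituted alkene. Hydride must attack C4 only, leaving the C5–O bond and its configuration intact.

6 ⇒ 5. The two epoxide C–O bonds are cut, giving a 1-substituted cyclohexa-1,4-diene. The forward step must choose the trisubstituted alkene over the disubstituted one and one of its two faces.

5 ⇒ 4. The diene is the dihydro form of a monoalkylbenzene, so restoring the arene removes all ring functionality. The reduction must place the alkyl group on a double bond and must be run before the second arene and the alkyne exist.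

4 ⇒ 1 + 2. The C(aryl)–C1′ bond is cut to an aryl Grignard reagent and an eleven-carbon ω-bromo alcohol, both purchasable. Alkoxide 3 protects the hydroxyl in the flask.

## Other disconnections considered

Alternative 1: The ring is cut at C4–C5 and the C2=C3 π bond is returned to a vinyl group on C2. This unfolds the carbocycle into the six-membered lactone A2, in which the carbonyl carbon is C1′, the α-carbon is C5 and the alkoxy carbon is C2. Forward, the silyl ketene acetal of A2 would undergo an Ireland–Claisen rearrangement through the boat geometry that the lactone ring enforces. It would join C5 to C4, place the double bond at C2=C3 and release the carboxyl group, giving acid A1.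
- In its favour: the carbocycle, the alkene position and the quaternary centre C5 come from one concerted step. The C1/C5 relationship follows from suprafacial transfer out of the 5,6-cis lactone, which is as secure as the tether of the chosen plan (equal on this point). No elimination is needed to place the alkene (better on this point).
- Against it here: A1 ends in a carboxyl carbon on the quaternary C5. Fifteen chain carbons would have to be attached at a neopentyl-type, β-silyloxy position. That means either olefination of the derived aldehyde followed by a reduction that must spare C2=C3 and the (Z)-alkene, or an sp3–sp3 coupling at a hindered centre. A2 also needs two controlled stereocentres before the key step.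
- Comparison: on mechanism the two plans are comparable, both being stereospecific and substrate-controlled. On structure the chosen plan fits better, because the benzene ipso carbon brings the chain with it. On step economy the alternative would be longer than eleven steps once lactone synthesis and chain extension are counted.

Alternative 2: The ring is opened completely, at C1–C6, C3–C4 and C2–C3. C5 becomes the quaternary carbon of epoxy tosylate A3, made by Ti(OiPr)4/tartrate/t-BuOOH epoxidation of a 2-substituted allylic alcohol that already carries the (Z)-configured chain. C1 and C2 come from 2-methyl-1,3-dithiane A4, and C3 is a one-carbon nucleophile added later. Forward, lithiated A4 would open the oxirane of A3 at its methylene carbon. The released C5 alkoxide would displace the tosylate and give the transposed epoxide A5 without touching the C5 stereocentre.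
- In its favour: C5 would be set by an allylic-alcohol epoxidation whose sense and level of induction are more predictable than the dioxirane epoxidation of a cyclohexadiene used in the chosen plan (better on this point). The (Z)-alkene can be present from the start, since no electrophilic halogen is used, so the late semi-hydrogenation disappears (also better). The assembly is convergent.
- Against it here: after A5, three more events are needed, namely opening at C4 by the C3 nucleophile, unmasking of the dithiane beside a (Z)-alkene, and an intramolecular aldol condensation. They lead to the β-hydroxy enone A6, where loss of water from C5 would head toward a phenol. C1 would then depend on a 1,3-directed carbonyl reduction, with no geometric lock on the cis outcome.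
- Comparison: on mechanism, C5 is equally safe in both plans, but C1 is better secured by the tether of the chosen plan. On structure, the chosen plan takes all six ring carbons from benzene, whereas this one builds the ring from three pieces. On step economy the count would be about equal at best.

Alternative 3: Two ring bonds are cut, C1–C2 and C3–C4. The ring divides into the achiral cyclobutanone A7 (C1, C6, C5, C4, with the silyloxy group and chain on C5) and ethyne A8 (C2, C3). Forward, zerovalent nickel (Ni(cod)2 with a chiral phosphine) would couple the carbonyl carbon with A8 by oxidative cyclisation. β-Carbon elimination would then cleave one of the two enantiotopic C1–CH2 bonds, and reductive elimination would form C3–C4 to give enone A9.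
- In its favour: it would be the shortest plan, about seven or eight steps against eleven, since A9 needs only carbonyl reduction and desilylation (better on step economy). The chain and its (Z)-alkene are complete before the ring is made, and the ring alkene appears where it is needed.
- Against it here: the catalyst must distinguish two α-methylene groups that differ only through a remote quaternary centre bearing a silyloxy group and an n-alkyl chain. Ethyne tends to oligomerise at low-valent nickel, and the insertion is best established for internal alkynes. A9 shares the β-elimination liability of A6. C1 again rests on a 1,2-reduction without a locked facial preference.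
- Comparison: on mechanism the alternative depends on an enantio-determining organometallic step with no close analogy for this substitution pattern, whereas each step of the chosen plan belongs to an established class. On structure both use the symmetry of a simple ring precursor and are equal in that respect.

Key step: step 8

Remarks on the chemistry:
- Locants C1 to C6 and C1′ to C16′ in the explanations are those defined above; systematic names use their own locants.
- The bridged iodocarbonate is named with the chain on C1 and iodine on C6 of the 2,4-dioxabicyclo[3.3.1]nonan-3-one skeleton, the lowest locants for that connectivity.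
- Phenylmagnesium bromide (THF solution) and the L-fructose-derived epoxidation ketone are assumed to be purchased; the ketone is a catalyst and contributes no atoms.
- The L-fructose-derived ketone is specified because, on the spiro transition-state model for 1-substituted cyclohexenes, the D-fructose-derived ketone would place oxygen on the opposite face.

## Route

Step 1
Reactants: 1 11-bromoundecan-1-ol; 2 phenylmagnesium bromide
Product: 4 11-phenylundecan-1-ol, via bromomagnesium 11-bromoundecan-1-olate 3 (not isolated)
Conditions: 2 (2.3 equiv), Li2CuCl4 (3 mol %), THF, −10 °C → rt; aq. NH4Cl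
Reagents that add atoms: none
Why: Copper-catalysed Kochi-type cross-coupling of an aryl Grignard reagent with a primary alkyl bromide; the first equivalent of 2 converts the hydroxyl into the inert magnesium alkoxide 3, so no protecting group is needed.

Step 2
Reactants: 4 11-phenylundecan-1-ol
Product: 5 11-(cyclohexa-1,4-dien-1-yl)undecan-1-ol
Conditions: Li (5 equiv), NH3(l)–THF, t-BuOH, −78 → −33 °C; NH4Cl
Reagents that add atoms: none
Why: Birch reduction of a monoalkylbenzene leaves the alkyl group on a double bond and gives the unconjugated 1,4-diene; the side-chain hydroxyl is inert, and the step precedes the introduction of the second arene and the alkyne.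

Step 3
Reactants: 5 11-(cyclohexa-1,4-dien-1-yl)undecan-1-ol
Product: 6 11-[(1R,6S)-7-oxabicyclo[4.1.0]hept-3-en-1-yl]undecan-1-ol
Conditions: L-fructose-derived ketone (1,2:4,5-di-O-isopropylidene-β-L-erythro-2,3-hexodiulo-2,6-pyranose, 30 mol %), Oxone (2KHSO5·KHSO4·K2SO4, 1.4 equiv KHSO5), K2CO3, Bu4NHSO4, MeCN–CH2(OMe)2/aq. Na2B4O7 buffer with Na2H2EDTA (pH 10.5), −10 → 0 °C
Reagents that add atoms: potassium peroxymonosulfate (oxidant of Oxone), [K+].[O-]S(=O)(=O)OO
Why: Shi asymmetric epoxidation: the chiral dioxirane transfers oxygen through a spiro transition state to the electron-richer trisubstituted alkene in preference to the cis-disubstituted one. The L-fructose-derived ketone should deliver oxygen to the face that gives (1R,6S), which fixes the future C5 stereocentre.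

Step 4
Reactants: 6 11-[(1R,6S)-7-oxabicyclo[4.1.0]hept-3-en-1-yl]undecan-1-ol
Product: 7 (1S)-1-(11-hydroxyundecyl)cyclohex-3-en-1-ol
Conditions: LiAlH4 (2 equiv), THF, 0 → 50 °C; H2O, aq. NaOH
Reagents that add atoms: none
Why: Hydride opens the trisubstituted epoxide by SN2 attack at the less substituted ring carbon (C4), the regiochemistry known for 1-alkylcyclohexene oxides. The C–O bond at the quaternary carbon is not broken, so its configuration is carried into C5 as (S).

Step 5
Reactants: 7 (1S)-1-(11-hydroxyundecyl)cyclohex-3-en-1-ol
Product: 8 (1S)-1-(11-iodoundecyl)cyclohex-3-en-1-ol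
Conditions: I2 (1.15 equiv), PPh3 (1.2 equiv), imidazole (1.5 equiv), CH2Cl2, 0 °C → rt
Reagents that add atoms: iodine, II
Why: Appel-type (Garegg–Samuelsson) iodination: the primary hydroxyl forms the alkoxyphosphonium ion and is displaced by iodide in an SN2 step, whereas the hindered tertiary ring hydroxyl does not react at this temperature.

Step 6
Reactants: 8 (1S)-1-(11-iodoundecyl)cyclohex-3-en-1-ol; 9 5-phenylpent-1-yne
Product: 11 (1S)-1-(16-phenylhexadec-12-yn-1-yl)cyclohex-3-en-1-ol, via lithium 5-phenylpent-1-yn-1-ide 10 (not isolated)
Conditions: 9 (2.5 equiv), n-BuLi (2.4 equiv), THF, −78 → 0 °C; then 8, DMPU, 0 °C → rt; aq. NH4Cl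
Reagents that add atoms: none
Why: SN2 alkylation of a lithium acetylide by a primary iodide in THF–DMPU forms C11′–C12′; one equivalent of 10 is spent on the tertiary hydroxyl, whose hindered lithium alkoxide does not compete as a nucleophile.

Step 7
Reactants: 11 (1S)-1-(16-phenylhexadec-12-yn-1-yl)cyclohex-3-en-1-ol; 12 di-tert-butyl dicarbonate
Product: 14 tert-butyl (1S)-1-(16-phenylhexadec-12-yn-1-yl)cyclohex-3-en-1-yl carbonate, via lithium (1S)-1-(16-phenylhexadec-12-yn-1-yl)cyclohex-3-en-1-olate 13 (not isolated)
Conditions: n-BuLi (1.05 equiv), THF, −78 °C; then 12 (1.5 equiv), −78 °C → rt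
Reagents that add atoms: none
Why: O-Acylation of a lithium tertiary alkoxide with 12 is the standard route to tert-butyl carbonates of hindered alcohols; the internal alkyne has no acidic hydrogen and the C5 centre is not involved.

Step 8
Reactants: 14 tert-butyl (1S)-1-(16-phenylhexadec-12-yn-1-yl)cyclohex-3-en-1-yl carbonate
Product: 15 (1S,5S,6S)-6-iodo-1-(16-phenylhexadec-12-yn-1-yl)-2,4-dioxabicyclo[3.3.1]nonan-3-one
Conditions: IBr (1.15 equiv, CH2Cl2 solution), PhMe, −85 °C; aq. Na2S2O3–NaHCO3
Reagents that add atoms: iodine monobromide, IBr
Why: IBr forms an iodonium ion on the C1=C2 alkene reversibly on either face, but only the ion on the face opposite the axial C5 carbonate (the chain prefers the equatorial site) can be captured. The carbonyl oxygen attacks C1 from its own face in an anti, trans-diaxial opening, and the resulting 2-tert-butoxy-1,3-dioxan-2-ylium ion loses the tert-butyl group as tert-butyl bromide. The closest known reaction is the iodocarbonate cyclisation of homoallylic tert-butyl carbonates to 1,3-syn diol carbonates, here closing a bridged carbonate as in the iodolactonisation of cyclohex-3-enecarboxylic acids. The one new ring, the six-membered cyclic carbonate, closes in the 6-exo mode; attack at C2 would need a seven-membered carbonate bridged across a boat. C1 is set (S) by the tether, which reaches only the face of the C5 oxygen, so the cis-1,3 relationship follows from the C5 configuration. C2 is set (S) by the anti addition, which places iodine axial and trans to the new C1–O bond. The step needs chemoselectivity for the ring alkene over the C12′≡C13′ alkyne and the arene. This should be secured by the much lower reactivity of alkynes toward electrophilic iodine, by the anchimeric capture available only to the ring alkene, and by a slight excess of reagent at −85 °C.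

Step 9
Reactants: 15 (1S,5S,6S)-6-iodo-1-(16-phenylhexadec-12-yn-1-yl)-2,4-dioxabicyclo[3.3.1]nonan-3-one
Product: 16 (1S,5S)-1-(16-phenylhexadec-12-yn-1-yl)-2,4-dioxabicyclo[3.3.1]non-6-en-3-one
Conditions: DBU (3 equiv), PhMe, 80 °C
Reagents that add atoms: none
Why: E2 dehydroiodination of the kind used on bicyclic iodolactones: the only β-hydrogen that can be anti-periplanar to the axial iodide is on C3, because the C1 hydrogen is cis to iodine and C1 is a bridgehead. The double bond should therefore form at C2=C3 with both stereocentres untouched.

Step 10
Reactants: 16 (1S,5S)-1-(16-phenylhexadec-12-yn-1-yl)-2,4-dioxabicyclo[3.3.1]non-6-en-3-one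
Product: 17 (1S,3S)-1-(16-phenylhexadec-12-yn-1-yl)cyclohex-4-ene-1,3-diol
Conditions: K2CO3 (0.5 equiv), MeOH, rt
Reagents that add atoms: none
Why: Base-catalysed methanolysis of the cyclic carbonate breaks only acyl C–O bonds, so both hydroxyls are released with retention; with the iodide already removed, no epoxide can form.

Step 11
Reactants: 17 (1S,3S)-1-(16-phenylhexadec-12-yn-1-yl)cyclohex-4-ene-1,3-diol
Product: 18 (1S,3S)-1-[(12Z)-16-phenylhexadec-12-en-1-yl]cyclohex-4-ene-1,3-diol
Conditions: H2 (1 atm), Pd/CaCO3–Pb(OAc)2 (Lindlar catalyst), quinoline, EtOAc, rt, stopped at 1 equiv H2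
Reagents that add atoms: none
Why: Lindlar semi-hydrogenation: syn delivery of hydrogen on the poisoned palladium surface should give the (Z)-alkene, while the disubstituted ring alkene and the allylic alcohol are left alone when uptake is stopped at one equivalent.

## Compound list

1 | 11-bromoundecan-1-ol | OCCCCCCCCCCCBr | starting material
2 | phenylmagnesium bromide | Br[Mg]c1ccccc1 | starting material
3 | bromomagnesium 11-bromoundecan-1-olate | BrCCCCCCCCCCCO[Mg]Br | intermediate (not isolated)
4 | 11-phenylundecan-1-ol | OCCCCCCCCCCCc1ccccc1 | intermediate
5 | 11-(cyclohexa-1,4-dien-1-yl)undecan-1-ol | OCCCCCCCCCCCC1=CCC=CC1 | intermediate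
6 | 11-[(1R,6S)-7-oxabicyclo[4.1.0]hept-3-en-1-yl]undecan-1-ol | C1=CC[C@@H]2O[C@]2(CCCCCCCCCCCO)C1 | intermediate
7 | (1S)-1-(11-hydroxyundecyl)cyclohex-3-en-1-ol | C1=CCC[C@@](O)(CCCCCCCCCCCO)C1 | intermediate
8 | (1S)-1-(11-iodoundecyl)cyclohex-3-en-1-ol | C1=CCC[C@@](O)(CCCCCCCCCCCI)C1 | intermediate
9 | 5-phenylpent-1-yne | C#CCCCc1ccccc1 | starting material
10 | lithium 5-phenylpent-1-yn-1-ide | [Li]C#CCCCc1ccccc1 | intermediate (not isolated)
11 | (1S)-1-(16-phenylhexadec-12-yn-1-yl)cyclohex-3-en-1-ol | C1=CCC[C@@](O)(CCCCCCCCCCCC#CCCCc2ccccc2)C1 | intermediate
12 | di-tert-butyl dicarbonate | CC(C)(C)OC(=O)OC(=O)OC(C)(C)C | starting material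
13 | lithium (1S)-1-(16-phenylhexadec-12-yn-1-yl)cyclohex-3-en-1-olate | C1=CCC[C@@](O[Li])(CCCCCCCCCCCC#CCCCc2ccccc2)C1 | intermediate (not isolated)
14 | tert-butyl (1S)-1-(16-phenylhexadec-12-yn-1-yl)cyclohex-3-en-1-yl carbonate | C1=CCC[C@@](OC(=O)OC(C)(C)C)(CCCCCCCCCCCC#CCCCc2ccccc2)C1 | intermediate
15 | (1S,5S,6S)-6-iodo-1-(16-phenylhexadec-12-yn-1-yl)-2,4-dioxabicyclo[3.3.1]nonan-3-one | O=C1O[C@@H]2[C@@H](I)CC[C@](CCCCCCCCCCCC#CCCCc3ccccc3)(O1)C2 | intermediate
16 | (1S,5S)-1-(16-phenylhexadec-12-yn-1-yl)-2,4-dioxabicyclo[3.3.1]non-6-en-3-one | O=C1O[C@@H]2C=CC[C@](CCCCCCCCCCCC#CCCCc3ccccc3)(O1)C2 | intermediate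
17 | (1S,3S)-1-(16-phenylhexadec-12-yn-1-yl)cyclohex-4-ene-1,3-diol | O[C@@H]1C=CC[C@@](O)(CCCCCCCCCCCC#CCCCc2ccccc2)C1 | intermediate
18 | (1S,3S)-1-[(12Z)-16-phenylhexadec-12-en-1-yl]cyclohex-4-ene-1,3-diol | O[C@@H]1C=CC[C@@](O)(CCCCCCCCCCC/C=C\CCCc2ccccc2)C1 | target

Total step count: 11. Longest linear sequence: 11 steps (1 to 18); the route is linear, with 2, 9 and 12 purchased.

## Least certain steps

Step 8 (key step). What is most likely to go wrong:
- Cyclisation through the hindered tertiary carbonate may be slow, so that bromide captures the iodonium ion intermolecularly (plain anti iodobromination of the ring alkene).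
- The tertiary carbonate may ionise at C5 under the acid generated.
- Slow electrophilic attack on the alkyne may set in if excess reagent or higher temperature is needed.

Fallback, setting out from 11 and returning at 17:
- The homoallylic tertiary hydroxyl of 11 directs a VO(acac)2/t-BuOOH epoxidation of the C1=C2 alkene to its own face. This gives the cis-epoxy alcohol (1S,3S,6R)-3-(16-phenylhexadec-12-yn-1-yl)-7-oxabicyclo[4.1.0]heptan-3-ol F1.
- PhSeNa (from PhSeSePh and NaBH4 in ethanol) opens F1 trans-diaxially at C2, the carbon where axial attack is possible in the half-chair with the chain equatorial. This gives the hydroxy selenide (1S,3S,4S)-4-(phenylselanyl)-1-(16-phenylhexadec-12-yn-1-yl)cyclohexane-1,3-diol F2.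
- Oxidation with H2O2 and syn elimination of the selenoxide away from the carbinol carbon should give 17, which then enters step 11.

Step 3. What is most likely to go wrong:
- Facial discrimination may be incomplete, because the substituent on the trisubstituted alkene is only an unbranched chain.
- Site selectivity may be lost, with over-oxidation at the second ring alkene.
- The homoallylic epoxide may open or aromatise under acid during isolation.

Fallback, setting out from 17 and returning to 17:
- The material is carried forward at whatever enantiomeric purity step 3 provides.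
- The secondary allylic hydroxyl of 17 is esterified selectively with (2S)-2-methoxy-2-phenylacetic acid (DCC, DMAP). This gives (1S,5S)-5-hydroxy-5-(16-phenylhexadec-12-yn-1-yl)cyclohex-2-en-1-yl (2S)-2-methoxy-2-phenylacetate F3.
- The minor enantiomer gives the diastereomer (1R,5R)-5-hydroxy-5-(16-phenylhexadec-12-yn-1-yl)cyclohex-2-en-1-yl (2S)-2-methoxy-2-phenylacetate F4, which is removed by chromatography or crystallisation.
- K2CO3 in methanol then returns stereochemically homogeneous 17.

Step 1. What is most likely to go wrong:
- Transmetalation of the aryl Grignard reagent to copper may be slow in the presence of the aggregated magnesium alkoxide.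
- This would allow homocoupling to biphenyl and reduction or elimination of the alkyl bromide.

Fallback, setting out from 1 and returning at 4, with the polarity of the coupling reversed:
- Silylation of 1 (TBSCl, imidazole) gives tert-butyl[(11-bromoundecyl)oxy]dimethylsilane F5.
- Magnesium in THF converts F5 into {11-[(tert-butyldimethylsilyl)oxy]undecyl}magnesium bromide F6.
- Ni(dppp)Cl2-catalysed Kumada–Corriu coupling of F6 with bromobenzene gives tert-butyldimethyl[(11-phenylundecyl)oxy]silane F7.
- Bu4NF releases 4.

Step 11. What is most likely to go wrong:
- Over-reduction of the alkyne or of the ring alkene.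
- Partial (Z) to (E) isomerisation on the catalyst.
- Hydrogenolysis of the allylic C1–O bond.

Fallback, setting out from 16 and returning at 18, with hydroboration and protonolysis in place of catalytic hydrogenation:
- Dicyclohexylborane adds syn to the alkyne of 16, which has no free hydroxyl, much faster than to the hindered ring alkene. Two regioisomers would form: (1S,5S)-1-[(12Z)-13-(dicyclohexylboranyl)-16-phenylhexadec-12-en-1-yl]-2,4-dioxabicyclo[3.3.1]non-6-en-3-one F8 and (1S,5S)-1-[(12Z)-12-(dicyclohexylboranyl)-16-phenylhexadec-12-en-1-yl]-2,4-dioxabicyclo[3.3.1]non-6-en-3-one F9.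
- Protonolysis of both with acetic acid, with retention, converges on (1S,5S)-1-[(12Z)-16-phenylhexadec-12-en-1-yl]-2,4-dioxabicyclo[3.3.1]non-6-en-3-one F10.
- K2CO3 in methanol cleaves the carbonate of F10 to give 18.

## Further compounds

F1 | step 8 | (1S,3S,6R)-3-(16-phenylhexadec-12-yn-1-yl)-7-oxabicyclo[4.1.0]heptan-3-ol | C1C[C@H]2O[C@H]2C[C@]1(O)CCCCCCCCCCCC#CCCCc3ccccc3
F2 | step 8 | (1S,3S,4S)-4-(phenylselanyl)-1-(16-phenylhexadec-12-yn-1-yl)cyclohexane-1,3-diol | O[C@@H]1[C@@H]([Se]c2ccccc2)CC[C@@](O)(CCCCCCCCCCCC#CCCCc3ccccc3)C1
F3 | step 3 | (1S,5S)-5-hydroxy-5-(16-phenylhexadec-12-yn-1-yl)cyclohex-2-en-1-yl (2S)-2-methoxy-2-phenylacetate | CO[C@@H](c1ccccc1)C(=O)O[C@@H]2C=CC[C@@](O)(CCCCCCCCCCCC#CCCCc3ccccc3)C2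
F4 | step 3 | (1R,5R)-5-hydroxy-5-(16-phenylhexadec-12-yn-1-yl)cyclohex-2-en-1-yl (2S)-2-methoxy-2-phenylacetate | CO[C@@H](c1ccccc1)C(=O)O[C@H]2C=CC[C@](O)(CCCCCCCCCCCC#CCCCc3ccccc3)C2
F5 | step 1 | tert-butyl[(11-bromoundecyl)oxy]dimethylsilane | CC(C)(C)[Si](C)(C)OCCCCCCCCCCCBr
F6 | step 1 | {11-[(tert-butyldimethylsilyl)oxy]undecyl}magnesium bromide | CC(C)(C)[Si](C)(C)OCCCCCCCCCCC[Mg]Br
F7 | step 1 | tert-butyldimethyl[(11-phenylundecyl)oxy]silane | CC(C)(C)[Si](C)(C)OCCCCCCCCCCCc1ccccc1
F8 | step 11 | (1S,5S)-1-[(12Z)-13-(dicyclohexylboranyl)-16-phenylhexadec-12-en-1-yl]-2,4-dioxabicyclo[3.3.1]non-6-en-3-one | O=C1O[C@@H]2C=CC[C@](CCCCCCCCCCC/C=C(\CCCc3ccccc3)B(C4CCCCC4)C5CCCCC5)(O1)C2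
F9 | step 11 | (1S,5S)-1-[(12Z)-12-(dicyclohexylboranyl)-16-phenylhexadec-12-en-1-yl]-2,4-dioxabicyclo[3.3.1]non-6-en-3-one | O=C1O[C@@H]2C=CC[C@](CCCCCCCCCCC/C(B(C4CCCCC4)C5CCCCC5)=C\CCCc3ccccc3)(O1)C2
F10 | step 11 | (1S,5S)-1-[(12Z)-16-phenylhexadec-12-en-1-yl]-2,4-dioxabicyclo[3.3.1]non-6-en-3-one | O=C1O[C@@H]2C=CC[C@](CCCCCCCCCCC/C=C\CCCc3ccccc3)(O1)C2
A1 | alternative 1 | (1S,5S)-1,5-bis[(tert-butyldimethylsilyl)oxy]cyclohex-3-ene-1-carboxylic acid | CC(C)(C)[Si](C)(C)O[C@@H]1C=CC[C@@](O[Si](C)(C)C(C)(C)C)(C(=O)O)C1
A2 | alternative 1 | (5S,6S)-3,5-bis[(tert-butyldimethylsilyl)oxy]-6-ethenyloxan-2-one (C3 configuration immaterial) | O=C1C(O[Si](C)(C)C(C)(C)C)C[C@H](O[Si](C)(C)C(C)(C)C)[C@H](C=C)O1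
A3 | alternative 2 | [(2R)-2-[(12Z)-16-phenylhexadec-12-en-1-yl]oxiran-2-yl]methyl 4-methylbenzenesulfonate | Cc1ccc(cc1)S(=O)(=O)OC[C@@]2(CCCCCCCCCCC/C=C\CCCc3ccccc3)CO2
A4 | alternative 2 | 2-methyl-1,3-dithiane | CC1SCCCS1
A5 | alternative 2 | 2-methyl-2-{[(2R)-2-[(12Z)-16-phenylhexadec-12-en-1-yl]oxiran-2-yl]methyl}-1,3-dithiane | CC1(SCCCS1)C[C@]2(CCCCCCCCCCC/C=C\CCCc3ccccc3)CO2
A6 | alternative 2 | (5S)-5-hydroxy-5-[(12Z)-16-phenylhexadec-12-en-1-yl]cyclohex-2-en-1-one | O=C1C=CC[C@@](O)(CCCCCCCCCCC/C=C\CCCc2ccccc2)C1
A7 | alternative 3 | 3-[(tert-butyldimethylsilyl)oxy]-3-[(12Z)-16-phenylhexadec-12-en-1-yl]cyclobutan-1-one | O=C1CC(O[Si](C)(C)C(C)(C)C)(CCCCCCCCCCC/C=C\CCCc2ccccc2)C1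
A8 | alternative 3 | ethyne | C#C
A9 | alternative 3 | (5S)-5-[(tert-butyldimethylsilyl)oxy]-5-[(12Z)-16-phenylhexadec-12-en-1-yl]cyclohex-2-en-1-one | O=C1C=CC[C@@](O[Si](C)(C)C(C)(C)C)(CCCCCCCCCCC/C=C\CCCc2ccccc2)C1
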